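The closed, stirred vessel holds a chain of steps, and what enters that chain is set by the partner.

all flasks: substrate 0.20 M
- Saturday's: partner 0.50 equiv; second reagent 0.70 equiv; third reagent 0.95 equiv; temperature 5 °C; the very flask that is asked about, followed so far
- Monday's: partner 0.50 equiv; second reagent 0.70 equiv; third reagent 0.95 equiv; temperature 0 °C; run made earlier
- flask: partner 0.500 equiv; second reagent 0.700 equiv; third reagent 0.950 equiv; temperature 5 °C; time 30 h

| run | time / h | target / % |
|---|---|---|
| Saturday's | 1.33 | 1.1 |
| Saturday's | 3.00 | 2.2 |
| Saturday's | 8.00 | 9.4 |
| Saturday's | 20.0 | 15.1 |
| Monday's | 1.33 | 0.3 |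
| Monday's | 3.00 | 1.3 |
| Monday's | 8.00 | 4.7 |
| Monday's | 20.0 | 15.1 |

(standard deviation of a reading: 0.5 percentage points)

- target, in percent of the substrate first charged, at 30 h
- what to do for the largest gain in target; "none" if nothing gains more than 2 percentage points (dusk / autumn / midnight / dawn / none)
- target present, with what was taken out counted in, in percent of the substrate first charged, after dusk
- target present, with what was taken out counted in, in percent of the substrate first charged, after autumn

- removed target is counted in
- candidate steps: intermediate B -> side product; second reagent + intermediate A -> intermediate B; third reagent + intermediate B -> target; second reagent + target -> over-reaction product; substrate + partner -> intermediate A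
- additions bring no volume worth counting

- dusk: at 30 h take out 90 % of the target then present, then wait 15 h
- autumn: at 30 h add partner, 50.0 % of the amount charged, then wait 15 h
- midnight: change nothing and wait 15 h more
- dawn: at 30 h raise the temperature by 10 K, then wait 15 h

Among the candidate steps, substrate and partner give intermediate A, second reagent turns that into intermediate B, and third reagent turns that into target. Intermediate B can also leak to side product, and second reagent can attack target. One partner admits one substrate, and its 0.500 equiv stands below the other charges, so I treat it as the limiting reagent. I carry the entry ceiling, the fraction of the substrate charge that the partner can admit to the chain, here 50.0 %.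

Saturday's run is this flask so far. It starts slowly, at 1.1 % after 1.33 h, since target lies behind two intermediates. From 3.00 h to 8.00 h it climbs 0.0144 h⁻¹ of the charge, and from there to 20.0 h the slope is 0.00475 h⁻¹, less by a factor of 3.03. At 8.00 h Saturday's reading is twice Monday's, so the warmer run is ahead at that time. With that fall in slope I place Saturday's knee roughly between 8.00 h and 20.0 h, no closer. I take Saturday's last reading, 15.1 %, a reading with its scatter of 0.5 percentage points, as the level the curve runs into, which is 30.2 % of the ceiling. I expect that level at the asked time, and dusk near it, since dusk admits nothing new. Autumn lifts the ceiling by 25.0 %, worth 7.5 points at the same share, above the margin, so I choose autumn.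

The forecast, below my level, gives 13 %, then 13.5 % after dusk and 15 % after autumn, and picks autumn: “Adding partner uses the excess substrate and forms more A”.

The flask gives 15.0 % and the best choice is none: autumn ends at 16.5 %, a gain of 1.5 points, and dusk at 15.9 %, a gain of 0.96 points.

    intermediate B → side product (k = 0.193 h⁻¹, Ea = 89.0 kJ mol⁻¹)
    second reagent + intermediate A → intermediate B (k = 1.40 M⁻¹ h⁻¹, Ea = 54.0 kJ mol⁻¹)
    third reagent + intermediate B → target (k = 1.19 M⁻¹ h⁻¹, Ea = 74.0 kJ mol⁻¹)
    second reagent + target → over-reaction product (k = 0.400 M⁻¹ h⁻¹, Ea = 71.0 kJ mol⁻¹)
    substrate + partner → intermediate A (k = 2.76 M⁻¹ h⁻¹, Ea = 62.0 kJ mol⁻¹)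
    (constants at 5 °C)

At 30.0 h this flask's substrate stands at 50.0 %, the charge less the ceiling 50.0 %, and it still reads 50.0 % at 300 h. Its partner is down to 0.0127 % of its own charge. In a neighbouring flask with 2.00 equiv of partner the ceiling is the whole charge, and there substrate stands at 0 % and target at 27.6 %. This flask itself is not at rest: over ten times the time its free second reagent falls from 24.9 % to 2.16 % of its charge, over-reaction product rises from 7.45 % to 18.6 %, and target falls from 15.0 % to 6.44 %.

(The earlier runs and the new flask are simulated with constants of no real substance, and the scatter is random.)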